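## Structural features

The target is a biflavone ether without stereocentres. It consists of an acacetin unit (rings A and C plus a 4-methoxyphenyl ring B) and an apigenin unit (rings A and C plus a para-phenylene ring B), each a 2-aryl-4H-chromen-4-one. The two halves are joined by a single diaryl ether oxygen between C8 of the acacetin ring A and C4' of the apigenin ring B. Because there is no stereogenic centre, no centres stand next to each other and only regiochemistry has to be controlled. The fragile features are:
- four phenols, two of them (C5 of each half) chelated to the C4 carbonyls;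
- the single 4'-methyl ether, which must outlive every deprotection;
- the 5,8-dioxygenated (hydroquinone-like) acacetin ring A, which oxidizes easily once O8 is free;
- the two pyranone rings, which open with hot hydroxide and can scramble the ring A pattern under forcing acid (Wessely–Moser isomerization).

The real difficulty is the ether at C8, which lies between O7 and the ring oxygen O1, together with the need to keep five oxygen functions apart with only one of them methylated. The key step exploits ring A of the apigenin half (C4a, C5, C6, C7, C8, C8a): a resorcinol with hydroxyls at C5 and C7 and hydrogens at C6 and C8, fused to ring C through the C4a–C8a bond. This is the pattern of a phenol assembled from a ketene seated on C8a of a preformed pyranone and a terminal ynol ether.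

## Logic of the disconnections

25 is traced back to 24 by cutting the three benzyl–oxygen bonds at O5 and O7 of the acacetin half and O7 of the apigenin half. Benzyl is chosen because it can be removed without touching the 4'-methyl ether. The gain is one neutral final step; the demand is that the reduction spare the two C2=C3 double bonds.

24 is cut through ring A of its apigenin half at C5–C6, C7–C8 and C5–C4a, giving 15 and 20. This removes a whole ring and leaves a monocyclic pyranone with a two-carbon diazoacetyl handle on C8a plus a two-carbon ynol ether. The ring appears with its oxygens already differentiated (free at C5, benzylated at C7). The forward step must excite only the diazoketone, must bond the ketene carbonyl carbon to the unsubstituted alkyne carbon, and must close on C4a. It must also cope with the thermal lability of 20.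

20 is cut at its O–C(sp) bond into 16 and 17, the latter supplying both alkyne carbons (the future C6 and C7). 20 cannot be stored, so it has to be made in one flask and used cold.

15 is cut at the C=N2 bond and goes back to methyl ketone 13. A carboxylic acid on the pyranone would not serve, because a diazoalkane would only esterify it, and the acid chloride route needs diazomethane. A methyl ketone takes the diazo group from a sulfonyl azide instead. The demand is clean enolization at the acetyl methyl of 13 and nowhere else.

13 is opened at the ring oxygen–carbon bond of its pyranone and its carbonyl is masked, giving ketal 12 and then the open-chain triketone 11. The heterocycle is thereby reduced to a linear chain. The acid that closes it must be mild enough for the benzyl ethers, and six-ring closure must win over five-ring closure onto the masked carbonyl.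

11 is cut between the future C4a and C8a into 9 and 10. 10 has no α-hydrogen and brings C8a, C5 and C8 in one piece with the acetyl already masked. The demand is formation of the dianion of 9 without metalation of the flavone.

9 is cut between the future C3 and C4 into 7 and 8, a simple C-acylation of a methyl ketone enolate.

7 is cut at the O–C4' bond of the diaryl ether and at the O5–benzyl bond, giving 4 and 5. The para-acetyl group of 5 activates the fluoride for displacement and is also the seed of ring C (C2 and C3). The demand is selectivity for O8 over the chelated O5, and exclusion of oxygen.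

4 is cut at the C8–O bond and goes back to 2. Persulfate oxidation para to the free 5-hydroxyl puts the oxygen on C8, which is why O5 must be free and O7 blocked at that stage.

2 is cut at the O7–benzyl bond and goes back to 1, which is bought with rings A, B and C of the acacetin half and the methyl ether in place.

## Other disconnections considered

Alternative 1: The cut goes through ring B of the apigenin half at C2'–C3' and C4'–C5'. The para-phenylene ring would come from the four diene carbons of methyl coumalate A1 and the two alkyne carbons of the aryl ethynyl ether A2, whose oxygen is the future C8–O–C4' bridge. Forward, A1 and A2 would be heated. Inverse-electron-demand [4+2] cycloaddition, with the nucleophilic terminal alkyne carbon bonding to C6 of A1, followed by decarboxylative cycloreversion of the bridged lactone, should give the para-aryloxybenzoate A3.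
- In its favour: the step is thermal and reagent-free and its para regiochemistry follows from the polarization of both partners. It needs neither light nor a diazo compound, so on safety it is the better key step. O8 is present from the start, so the persulfate oxidation is not needed; on the placing of O8 it is again the better.
- Against it: it builds the cheapest ring in the molecule, which is available as 5 with its activating group. The hindered ether bond is not avoided but moved into the preparation of A2 from a fully oxygenated phenol that itself takes several steps. A3 contains neither chromenone, so both pyranone rings, ring A of the apigenin half and the anisyl ring would all follow the key step, including a regioselective C-acylation at C4a between two oxygens.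
- Comparison: mechanistically the two plans are equal, both being pericyclic cascades that end in an arene. Structurally the chosen plan makes the one ring that must be made once 1 is bought, and it should be far shorter.

Alternative 2: Ring A of the acacetin half is taken apart at C8a–C4a, C5–C6 and C8–C8a. Forward, cyclobutenone A4 would be heated with ethoxyacetylene A5. Four-electron ring opening to a vinylketene, [2+2] cycloaddition, a second ring opening and six-electron closure should give phenol A6. A6 has the free hydroxyl where O1 is needed, three differently substituted oxygens, and the aryl ether at C8.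
- In its favour: this is the original thermal form of the benzannulation. It is better precedented than the photochemical variant chosen here and free of diazo compounds and light, so it is the better on precedent and on safety. It fixes the C8 ether and the identity of every ring A oxygen in one step, so it is the better on regiochemical certainty.
- Against it: A4 is not a trivial compound. The ethyl group that A5 leaves on O5 must later be removed beside the 4'-methyl ether, which chelation-assisted Lewis acid cleavage should allow at the cost of an extra selective step. After A6, the acacetin pyranone, its ring B and the entire apigenin half (grown from the aryl bromide) are still missing, whereas the chosen plan buys the acacetin half intact.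
- Comparison: in mechanism the two are the same ketene–ynol ether logic and therefore equal in kind. Step economy clearly favours the chosen plan.

Alternative 3: Only C5–C6 of the acacetin ring A is cut. Forward, the pyranone keto ester A7 would be converted by a strong lithium amide base into its dianion. The methyl ketone enolate carbon (C6) would attack the ester carbonyl (C5) on C4a in a Dieckmann-type Claisen closure, and the cyclic 1,3-diketone would aromatize by enolization to A8 with free hydroxyls at C5 and C7.
- In its favour: it is purely ionic chemistry without photochemistry or diazo compounds, so it is better on safety. Ring A appears unprotected with the correct oxygen pattern. The ether bond is made early by alkylation of a phenol at an sp3 carbon, which is easier than any arylation of a hindered phenol, so it is better on that bond. In topology (a resorcinol grown on a preformed pyranone) it is the equal of the chosen plan.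
- Against it: A7 is a densely substituted pyranone that needs a long preparation. The doubly activated carbanion next to the aryloxy group could trigger pyranone ring opening or O-acylation. A8 still lacks the whole apigenin half, which would have to be grown from the bromide by carbonylation and a full flavone synthesis with the phenols protected again.
- Comparison: it re-makes a ring that is sold as part of 1, so step economy favours the chosen plan.

Key step: step 9

Remarks on the chemistry (checks, corrections and assumptions):
- Each half is numbered as a flavone (O1, C2–C8a, primed locants for ring B). The target is achiral, so no configuration has to be set.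
- The atom mapping of the annulation was checked and 15 and 24 as drawn are consistent with it: diazo carbon → C8; acyl carbon with its oxygen → C5 and the 5-hydroxyl; terminal alkyne carbon → C6; oxygenated alkyne carbon → C7; pyranone C6 → C8a; pyranone C5 → C4a. C4a is the pyranone carbon α (not β) to the ring carbonyl.
- The pyranone carries an acetyl group (13) rather than a carboxylic acid, so that the diazo group comes from a sulfonyl azide and no diazomethane is used.
- Benzyl alkynyl ethers rearrange sigmatropically on mild heating (from about 60 °C). Step 9 is therefore run in two stages, with the excess of 20 removed before the thermal stage.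
- 8, 10 and the hydroxyacetophenone and aldehyde used in the fallbacks are assumed to be purchasable.

## Steps

Step 1
Reactants: 1 acacetin (5,7-dihydroxy-2-(4-methoxyphenyl)-4H-chromen-4-one)
Product: 2 7-(benzyloxy)-5-hydroxy-2-(4-methoxyphenyl)-4H-chromen-4-one
Conditions: BnBr (1.1 equiv), K2CO3 (1.2 equiv), DMF, 23 → 40 °C
Reagents that add atoms: benzyl bromide, BrCc1ccccc1
Why: Williamson etherification; the 7-hydroxyl is the more acidic and is not tied up in a hydrogen bond, whereas the 5-hydroxyl is chelated to the C4 carbonyl and should stay free with only a slight excess of carbonate.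

Step 2
Reactants: 2 7-(benzyloxy)-5-hydroxy-2-(4-methoxyphenyl)-4H-chromen-4-one
Product: 4 7-(benzyloxy)-5,8-dihydroxy-2-(4-methoxyphenyl)-4H-chromen-4-one, via potassium flavon-8-yl sulfate 3 (not isolated)
Conditions: K2S2O8 (1.5 equiv), aq. KOH, pyridine, 0 → 23 °C; acidify to pH 5 and extract unchanged 2; then conc. HCl, 85 °C, N2
Reagents that add atoms: potassium peroxodisulfate, [K+].[K+].[O-]S(=O)(=O)OOS(=O)(=O)[O-]; potassium hydroxide, [K+].[OH-] (its potassium is carried by 3 only)
Why: Elbs persulfate oxidation; the 5-phenoxide attacks a peroxide oxygen through its para carbon, which is C8, and the aryl sulfate 3 stays in the aqueous phase until acid hydrolysis frees the phenol. The reaction type is established for 7-O-alkyl-5-hydroxyflavones; unchanged 2 is recovered and recycled.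

Step 3
Reactants: 4 7-(benzyloxy)-5,8-dihydroxy-2-(4-methoxyphenyl)-4H-chromen-4-one; 5 4-fluoroacetophenone
Product: 7 8-(4-acetylphenoxy)-5,7-bis(benzyloxy)-2-(4-methoxyphenyl)-4H-chromen-4-one, via 5-hydroxy diaryl ether 6 (not isolated)
Conditions: 5 (1.5 equiv), K2CO3 (3 equiv), degassed DMF, 110 °C, N2; then BnBr (1.5 equiv), 60 °C
Reagents that add atoms: benzyl bromide, BrCc1ccccc1
Why: Nucleophilic aromatic substitution (addition–elimination) of the fluoride para to the acetyl group; the unchelated 8-phenoxide should react in preference to the chelated, peri-hindered 5-phenoxide. Once O8 is arylated the ring is no longer a free hydroquinone, and the chelated 5-hydroxyl is then benzylated in the same flask under more forcing Williamson conditions.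

Step 4
Reactants: 7 8-(4-acetylphenoxy)-5,7-bis(benzyloxy)-2-(4-methoxyphenyl)-4H-chromen-4-one; 8 1-acetyl-1H-benzotriazole
Product: 9 1-(4-{[5,7-bis(benzyloxy)-2-(4-methoxyphenyl)-4-oxo-4H-chromen-8-yl]oxy}phenyl)butane-1,3-dione
Conditions: LiN(SiMe3)2 (2.2 equiv), THF, −78 °C; 8 (1.1 equiv), −78 → 0 °C; 1 M HCl
Reagents that add atoms: none
Why: Crossed Claisen-type C-acylation of the kinetic lithium enolate of the only methyl ketone by an N-acylazole, with the second equivalent of base taking up the more acidic diketone as it forms. LiN(SiMe3)2 is non-nucleophilic and too weak to metalate the flavone C3–H, so the acacetin half should be untouched.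

Step 5
Reactants: 9 1-(4-{[5,7-bis(benzyloxy)-2-(4-methoxyphenyl)-4-oxo-4H-chromen-8-yl]oxy}phenyl)butane-1,3-dione; 10 ethyl 2,2-diethoxypropanoate
Product: 11 1-(4-{[5,7-bis(benzyloxy)-2-(4-methoxyphenyl)-4-oxo-4H-chromen-8-yl]oxy}phenyl)-6,6-diethoxyheptane-1,3,5-trione
Conditions: LiN(iPr)2 (2.3 equiv), THF, −78 → −30 °C; 10 (2 equiv), −78 → 0 °C; 1 M HCl to pH 4
Reagents that add atoms: none
Why: Claisen condensation of a β-diketone dianion, which reacts at its more basic terminal carbon. 10 cannot enolize and is activated by its two α-alkoxy groups, so it should acylate cleanly and cannot self-condense.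

Step 6
Reactants: 11 1-(4-{[5,7-bis(benzyloxy)-2-(4-methoxyphenyl)-4-oxo-4H-chromen-8-yl]oxy}phenyl)-6,6-diethoxyheptane-1,3,5-trione
Product: 13 8-[4-(6-acetyl-4-oxo-4H-pyran-2-yl)phenoxy]-5,7-bis(benzyloxy)-2-(4-methoxyphenyl)-4H-chromen-4-one, via ketal pyranone 12 (not isolated)
Conditions: CF3CO2H/CH2Cl2 (1:4), 0 → 23 °C; then H2O (5 vol%), 23 °C
Reagents that add atoms: water, O
Why: Acid-catalysed cyclodehydration of a 1,3,5-triketone to a 4-pyranone (enol oxygen onto the protonated carbonyl, then loss of water), followed by ketal hydrolysis. An α-keto ketal ionizes slowly, so ring closure should precede unmasking and no free 1,2-diketone is present that could close to a furanone; benzyl aryl ethers should tolerate dilute CF3CO2H at 23 °C.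

Step 7
Reactants: 13 8-[4-(6-acetyl-4-oxo-4H-pyran-2-yl)phenoxy]-5,7-bis(benzyloxy)-2-(4-methoxyphenyl)-4H-chromen-4-one
Product: 15 5,7-bis(benzyloxy)-8-{4-[6-(diazoacetyl)-4-oxo-4H-pyran-2-yl]phenoxy}-2-(4-methoxyphenyl)-4H-chromen-4-one, via trifluoroacetyl diketone 14 (not isolated)
Conditions: LiN(SiMe3)2 (1.1 equiv), THF, −78 °C; CF3CO2CH2CF3 (1.2 equiv), −78 °C; 1 M HCl work-up; then 4-AcNHC6H4SO2N3 (1.5 equiv), Et3N (1.5 equiv), H2O (1 equiv), MeCN, 23 °C, dark
Reagents that add atoms: 4-acetamidobenzenesulfonyl azide, CC(=O)Nc1ccc(S(=O)(=O)N=[N+]=[N-])cc1; 2,2,2-trifluoroethyl trifluoroacetate, O=C(OCC(F)(F)F)C(F)(F)F (its trifluoroacetyl group is carried by 14 only)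
Why: Detrifluoroacetylative (Regitz-type deacylative) diazo transfer; the acetyl methyl is the only enolizable position, its trifluoroacetyl derivative 14 is acidic enough for diazo transfer with triethylamine, and the trifluoroacetyl group is then cleaved in preference to the pyranonyl ketone. This is the standard entry to α,β-unsaturated and aryl diazomethyl ketones and avoids diazomethane; the sulfonyl azide chosen is among the less shock-sensitive transfer reagents.

Step 8
Reactants: 16 benzyl alcohol; 17 trichloroethylene
Product: 20 benzyl ethynyl ether, via dichlorovinyl ether 18 (not isolated), via lithium alkynyl ether 19 (not isolated)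
Conditions: KH (1.2 equiv), THF, 0 °C; 17 (1.1 equiv), −50 → 23 °C; n-BuLi (2.4 equiv), −78 → −40 °C; MeOH, −78 °C; cold pentane/H2O work-up, solution kept at or below 0 °C and used at once
Reagents that add atoms: n-butyllithium, [Li]CCCC (its lithium is carried by 19 only)
Why: Known one-flask ynol ether synthesis: the alkoxide adds anti to dichloroacetylene formed in solution from 17, giving the (E)-dichlorovinyl ether 18. n-BuLi then causes β-elimination and chlorine–lithium exchange to 19, which is protonated cold. The double-bond geometry of 18 is lost in the elimination; the whole sequence is kept cold and under inert gas because of the transient dichloroacetylene and the thermal lability of 20.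

Step 9
Reactants: 15 5,7-bis(benzyloxy)-8-{4-[6-(diazoacetyl)-4-oxo-4H-pyran-2-yl]phenoxy}-2-(4-methoxyphenyl)-4H-chromen-4-one; 20 benzyl ethynyl ether
Product: 24 5,7-bis(benzyloxy)-8-{4-[7-(benzyloxy)-5-hydroxy-4-oxo-4H-chromen-2-yl]phenoxy}-2-(4-methoxyphenyl)-4H-chromen-4-one, via pyranonylketene 21 (not isolated), via pyranonylcyclobutenone 22 (not isolated), via dienylketene 23 (not isolated)
Conditions: 20 (4 equiv), CH2Cl2 (0.01 M), 440 nm LEDs (long-pass filter > 400 nm), 15 °C, N2; evaporate excess 20 below 20 °C (0.1 mmHg); toluene, 80 °C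
Reagents that add atoms: none
Why: Blue light excites only the n→π* band of the diazoketone, and loss of N2 with 1,2-shift of the pyranonyl group (Wolff rearrangement) should give ketene 21. The electron-rich ynol ether 20 adds to this electron-poor ketene by [2+2] cycloaddition with its nucleophilic unsubstituted carbon bonding to the ketene carbonyl carbon, so that C5–C6 and C7–C8 form and the benzyloxy group sits on the future C7 of cyclobutenone 22. At 80 °C reversible four-electron electrocyclic opening of 22 gives dienylketene 23, of which only the isomer with the pyranone cis to the ketene can react on. Ring A closes by a thermally allowed six-electron electrocyclization in which the ketene carbon C5 bonds to pyranone carbon C4a, the only free position next to C8a, and tautomerization of the resulting dienone gives the phenol, whose hydroxyl is held by a hydrogen bond to the C4 carbonyl. The closest known reaction type is the second-generation Danheiser benzannulation of alkenyl, aryl and heteroaryl diazomethyl ketones with alkoxy- and siloxyalkynes. No stereocentre remains: the saturated ring carbon of 22 is formed as a racemate and becomes planar on ring opening. The step needs three selectivities: the regiochemistry of the [2+2], secured by the polarization of 20; excitation of the diazoketone alone, secured by the wavelength, since neither the dibenzyloxyflavone nor the arylpyranone absorbs above 400 nm; and survival of the benzyl enol ether, secured by removing the excess of 20 before heating, because 20 itself would rearrange sigmatropically at the temperature of the ring opening.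

Step 10
Reactants: 24 5,7-bis(benzyloxy)-8-{4-[7-(benzyloxy)-5-hydroxy-4-oxo-4H-chromen-2-yl]phenoxy}-2-(4-methoxyphenyl)-4H-chromen-4-one
Product: 25 5,7-dihydroxy-8-[4-(5,7-dihydroxy-4-oxo-4H-chromen-2-yl)phenoxy]-2-(4-methoxyphenyl)-4H-chromen-4-one (CNP0295851.0)
Conditions: H2 (1 atm), 10% Pd/C (water-wet), THF/MeOH (1:1), 23 °C, stopped as soon as 24 and the partly debenzylated intermediates are consumed
Reagents that add atoms: none
Why: Heterogeneous hydrogenolysis of benzyl aryl ethers, which is faster than reduction of the tetrasubstituted, electron-rich C2=C3 bonds of flavones; the aryl methyl ether and the diaryl ether are inert. Atmospheric pressure and wet catalyst under inert-gas purging keep the step safe.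

## Compound list

1 | acacetin, 5,7-dihydroxy-2-(4-methoxyphenyl)-4H-chromen-4-one | COc1ccc(-c2cc(=O)c3c(O)cc(O)cc3o2)cc1 | starting material
2 | 7-(benzyloxy)-5-hydroxy-2-(4-methoxyphenyl)-4H-chromen-4-one | COc1ccc(-c2cc(=O)c3c(O)cc(OCc4ccccc4)cc3o2)cc1 | intermediate
3 | potassium 7-(benzyloxy)-5-hydroxy-2-(4-methoxyphenyl)-4-oxo-4H-chromen-8-yl sulfate | COc1ccc(-c2cc(=O)c3c(O)cc(OCc4ccccc4)c(OS(=O)(=O)[O-])c3o2)cc1.[K+] | intermediate
4 | 7-(benzyloxy)-5,8-dihydroxy-2-(4-methoxyphenyl)-4H-chromen-4-one | COc1ccc(-c2cc(=O)c3c(O)cc(OCc4ccccc4)c(O)c3o2)cc1 | intermediate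
5 | 4-fluoroacetophenone | CC(=O)c1ccc(F)cc1 | starting material
6 | 8-(4-acetylphenoxy)-7-(benzyloxy)-5-hydroxy-2-(4-methoxyphenyl)-4H-chromen-4-one | COc1ccc(-c2cc(=O)c3c(O)cc(OCc4ccccc4)c(Oc4ccc(C(C)=O)cc4)c3o2)cc1 | intermediate
7 | 8-(4-acetylphenoxy)-5,7-bis(benzyloxy)-2-(4-methoxyphenyl)-4H-chromen-4-one | COc1ccc(-c2cc(=O)c3c(OCc4ccccc4)cc(OCc4ccccc4)c(Oc4ccc(C(C)=O)cc4)c3o2)cc1 | intermediate
8 | 1-acetyl-1H-benzotriazole | CC(=O)n1nnc2ccccc21 | starting material
9 | 1-(4-{[5,7-bis(benzyloxy)-2-(4-methoxyphenyl)-4-oxo-4H-chromen-8-yl]oxy}phenyl)butane-1,3-dione | COc1ccc(-c2cc(=O)c3c(OCc4ccccc4)cc(OCc4ccccc4)c(Oc4ccc(C(=O)CC(C)=O)cc4)c3o2)cc1 | intermediate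
10 | ethyl 2,2-diethoxypropanoate | CCOC(=O)C(C)(OCC)OCC | starting material
11 | 1-(4-{[5,7-bis(benzyloxy)-2-(4-methoxyphenyl)-4-oxo-4H-chromen-8-yl]oxy}phenyl)-6,6-diethoxyheptane-1,3,5-trione | COc1ccc(-c2cc(=O)c3c(OCc4ccccc4)cc(OCc4ccccc4)c(Oc4ccc(C(=O)CC(=O)CC(=O)C(C)(OCC)OCC)cc4)c3o2)cc1 | intermediate
12 | 5,7-bis(benzyloxy)-8-{4-[6-(1,1-diethoxyethyl)-4-oxo-4H-pyran-2-yl]phenoxy}-2-(4-methoxyphenyl)-4H-chromen-4-one | COc1ccc(-c2cc(=O)c3c(OCc4ccccc4)cc(OCc4ccccc4)c(Oc4ccc(-c5cc(=O)cc(C(C)(OCC)OCC)o5)cc4)c3o2)cc1 | intermediate
13 | 8-[4-(6-acetyl-4-oxo-4H-pyran-2-yl)phenoxy]-5,7-bis(benzyloxy)-2-(4-methoxyphenyl)-4H-chromen-4-one | COc1ccc(-c2cc(=O)c3c(OCc4ccccc4)cc(OCc4ccccc4)c(Oc4ccc(-c5cc(=O)cc(C(C)=O)o5)cc4)c3o2)cc1 | intermediate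
14 | 1-[6-(4-{[5,7-bis(benzyloxy)-2-(4-methoxyphenyl)-4-oxo-4H-chromen-8-yl]oxy}phenyl)-4-oxo-4H-pyran-2-yl]-4,4,4-trifluorobutane-1,3-dione | COc1ccc(-c2cc(=O)c3c(OCc4ccccc4)cc(OCc4ccccc4)c(Oc4ccc(-c5cc(=O)cc(C(=O)CC(=O)C(F)(F)F)o5)cc4)c3o2)cc1 | intermediate
15 | 5,7-bis(benzyloxy)-8-{4-[6-(diazoacetyl)-4-oxo-4H-pyran-2-yl]phenoxy}-2-(4-methoxyphenyl)-4H-chromen-4-one | [N-]=[N+]=CC(=O)c1cc(=O)cc(-c2ccc(Oc3c(OCc4ccccc4)cc(OCc4ccccc4)c4c(=O)cc(-c5ccc(OC)cc5)oc34)cc2)o1 | intermediate
16 | benzyl alcohol | OCc1ccccc1 | starting material
17 | trichloroethylene | ClC=C(Cl)Cl | starting material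
18 | benzyl (E)-1,2-dichlorovinyl ether | Cl/C=C(/Cl)OCc1ccccc1 | intermediate
19 | lithium (benzyloxy)ethynide | [Li]C#COCc1ccccc1 | intermediate
20 | benzyl ethynyl ether | C#COCc1ccccc1 | intermediate
21 | [6-(4-{[5,7-bis(benzyloxy)-2-(4-methoxyphenyl)-4-oxo-4H-chromen-8-yl]oxy}phenyl)-4-oxo-4H-pyran-2-yl]ketene | O=C=Cc1cc(=O)cc(-c2ccc(Oc3c(OCc4ccccc4)cc(OCc4ccccc4)c4c(=O)cc(-c5ccc(OC)cc5)oc34)cc2)o1 | intermediate
22 | 3-(benzyloxy)-4-[6-(4-{[5,7-bis(benzyloxy)-2-(4-methoxyphenyl)-4-oxo-4H-chromen-8-yl]oxy}phenyl)-4-oxo-4H-pyran-2-yl]cyclobut-2-en-1-one (racemic) | O=C1C=C(OCc2ccccc2)C1c1cc(=O)cc(-c2ccc(Oc3c(OCc4ccccc4)cc(OCc4ccccc4)c4c(=O)cc(-c5ccc(OC)cc5)oc34)cc2)o1 | intermediate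
23 | (3E)-3-(benzyloxy)-4-[6-(4-{[5,7-bis(benzyloxy)-2-(4-methoxyphenyl)-4-oxo-4H-chromen-8-yl]oxy}phenyl)-4-oxo-4H-pyran-2-yl]buta-1,3-dien-1-one | O=C=C/C(OCc1ccccc1)=C\c1cc(=O)cc(-c2ccc(Oc3c(OCc4ccccc4)cc(OCc4ccccc4)c4c(=O)cc(-c5ccc(OC)cc5)oc34)cc2)o1 | intermediate
24 | 5,7-bis(benzyloxy)-8-{4-[7-(benzyloxy)-5-hydroxy-4-oxo-4H-chromen-2-yl]phenoxy}-2-(4-methoxyphenyl)-4H-chromen-4-one | COc1ccc(-c2cc(=O)c3c(OCc4ccccc4)cc(OCc4ccccc4)c(Oc4ccc(-c5cc(=O)c6c(O)cc(OCc7ccccc7)cc6o5)cc4)c3o2)cc1 | intermediate
25 | 5,7-dihydroxy-8-[4-(5,7-dihydroxy-4-oxo-4H-chromen-2-yl)phenoxy]-2-(4-methoxyphenyl)-4H-chromen-4-one (CNP0295851.0) | COc1ccc(-c2cc(=O)c3c(O)cc(O)c(Oc4ccc(-c5cc(=O)c6c(O)cc(O)cc6o5)cc4)c3o2)cc1 | target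

## Step count and least certain steps

Total: 10 steps. Longest linear sequence: 9 steps (steps 1–7, 9 and 10; step 8 is a one-step side branch).

Step 9 (key step). The most likely failure is loss of the ketene before or after the cycloaddition. Possible paths are capture by adventitious nucleophiles or dimerization at the stage of 21, consumption of the ynol ether by sigmatropic rearrangement if the flask warms, and a slow six-electron closure onto the electron-poor pyranone carbon. In that last case the dienylketene would be diverted into oligomers or into acylation of the product phenol. The fallback abandons the annulation and builds the apigenin half by the chalcone route; it sets out from 4 and returns at 25. 4 would be arylated with 4-fluorobenzaldehyde (K2CO3, DMF, 100 °C) and benzylated in the same flask to give 4-{[5,7-bis(benzyloxy)-2-(4-methoxyphenyl)-4-oxo-4H-chromen-8-yl]oxy}benzaldehyde F1. Claisen–Schmidt condensation of F1 with purchased 1-[2,4-bis(benzyloxy)-6-hydroxyphenyl]ethanone (KOH, EtOH/THF, 23 °C) should give (E)-1-[2,4-bis(benzyloxy)-6-hydroxyphenyl]-3-(4-{[5,7-bis(benzyloxy)-2-(4-methoxyphenyl)-4-oxo-4H-chromen-8-yl]oxy}phenyl)prop-2-en-1-one F2. Oxidative cyclization (catalytic I2, DMSO, 120 °C) should then give 5,7-bis(benzyloxy)-8-{4-[5,7-bis(benzyloxy)-4-oxo-4H-chromen-2-yl]phenoxy}-2-(4-methoxyphenyl)-4H-chromen-4-one F3, and hydrogenolysis under the conditions of step 10 should give 25.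

Step 5. The amide base may metalate the acacetin-half flavone at C3, or the second deprotonation of the diketone may stay incomplete, so that the hindered ester is attacked slowly and the flavone is acylated or opened instead. The fallback replaces the kinetic dianion by a thermodynamic Claisen condensation with a far more electrophilic ester and reaches the diazoketone through the acid; it sets out from 9 and returns at 15. 9 would be condensed with diethyl oxalate (NaOEt, EtOH/THF, 23 °C) to ethyl 6-(4-{[5,7-bis(benzyloxy)-2-(4-methoxyphenyl)-4-oxo-4H-chromen-8-yl]oxy}phenyl)-2,4,6-trioxohexanoate F4. Cyclodehydration (CF3CO2H, CH2Cl2) should give ethyl 6-(4-{[5,7-bis(benzyloxy)-2-(4-methoxyphenyl)-4-oxo-4H-chromen-8-yl]oxy}phenyl)-4-oxo-4H-pyran-2-carboxylate F5. Saponification (LiOH, THF/H2O, 0 °C) should give 6-(4-{[5,7-bis(benzyloxy)-2-(4-methoxyphenyl)-4-oxo-4H-chromen-8-yl]oxy}phenyl)-4-oxo-4H-pyran-2-carboxylic acid F6. Oxalyl chloride with catalytic DMF should give 6-(4-{[5,7-bis(benzyloxy)-2-(4-methoxyphenyl)-4-oxo-4H-chromen-8-yl]oxy}phenyl)-4-oxo-4H-pyran-2-carbonyl chloride F7, and acylation of (trimethylsilyl)diazomethane (MeCN/THF, 0 °C) with loss of the silyl group should give 15. This path is two steps longer and uses a toxic diazoalkane, which is why it is only the reserve.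

Step 7. Enolization and trifluoroacetylation may be incomplete, or the electron-poor 2-acylpyranone may be opened by the amine and water of the diazo transfer, so that the transfer competes with degradation. The fallback avoids enolate chemistry and forms the diazo group by fragmentation of a sulfonylhydrazone; it sets out from 13 and returns at 15. Oxidation of the acetyl group of 13 (SeO2, dioxane/H2O, 90 °C) should give 2-[6-(4-{[5,7-bis(benzyloxy)-2-(4-methoxyphenyl)-4-oxo-4H-chromen-8-yl]oxy}phenyl)-4-oxo-4H-pyran-2-yl]-2-oxoacetaldehyde F8. Condensation at the aldehyde with tosylhydrazide (THF, 0 °C) should give the (E)-monotosylhydrazone of that glyoxal F9, and triethylamine (CH2Cl2, 23 °C) should expel sulfinate from it to give 15.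

Step 2. Low conversion and over-oxidation of the hydroquinone-like product to a quinone are likely, made worse by the poor solubility of 2 in aqueous base; persulfate oxidations of this kind are generally low-yielding. The fallback introduces O8 through a halide instead of an oxidation of the phenol; it sets out from 2 and returns at 7. Benzylation of 2 (BnBr, K2CO3, DMF, 70 °C) should give 5,7-bis(benzyloxy)-2-(4-methoxyphenyl)-4H-chromen-4-one F10. Iodination (N-iodosuccinimide, catalytic CF3CO2H, MeCN) should go to C8, the most nucleophilic position of the fully alkylated ring A, giving 5,7-bis(benzyloxy)-8-iodo-2-(4-methoxyphenyl)-4H-chromen-4-one F11. Miyaura borylation (B2pin2, PdCl2(dppf), KOAc, dioxane, 90 °C) should give the 8-pinacolboronate F12, which is oxidized without isolation (NaBO3·4H2O, THF/H2O) to 5,7-bis(benzyloxy)-8-hydroxy-2-(4-methoxyphenyl)-4H-chromen-4-one F13. Arylation of F13 with 5 (K2CO3, DMF, 110 °C) should give 7.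

Step 10. Over-reduction of a C2=C3 double bond to a flavanone may occur, or debenzylation may stall because the partly deprotected material precipitates on the catalyst. The fallback cleaves the ethers with a Lewis acid instead of hydrogen; it sets out from 24 and returns at 25. BCl3 with pentamethylbenzene as cation scavenger (CH2Cl2, −78 °C) should remove the three benzyl groups and leave the aryl methyl ether; it makes no new compound.

## Further compounds

F1 | step 9 | 4-{[5,7-bis(benzyloxy)-2-(4-methoxyphenyl)-4-oxo-4H-chromen-8-yl]oxy}benzaldehyde | O=Cc1ccc(Oc2c(OCc3ccccc3)cc(OCc3ccccc3)c3c(=O)cc(-c4ccc(OC)cc4)oc23)cc1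
F2 | step 9 | (E)-1-[2,4-bis(benzyloxy)-6-hydroxyphenyl]-3-(4-{[5,7-bis(benzyloxy)-2-(4-methoxyphenyl)-4-oxo-4H-chromen-8-yl]oxy}phenyl)prop-2-en-1-one | O=C(/C=C/c1ccc(Oc2c(OCc3ccccc3)cc(OCc3ccccc3)c3c(=O)cc(-c4ccc(OC)cc4)oc23)cc1)c1c(O)cc(OCc2ccccc2)cc1OCc1ccccc1
F3 | step 9 | 5,7-bis(benzyloxy)-8-{4-[5,7-bis(benzyloxy)-4-oxo-4H-chromen-2-yl]phenoxy}-2-(4-methoxyphenyl)-4H-chromen-4-one | COc1ccc(-c2cc(=O)c3c(OCc4ccccc4)cc(OCc4ccccc4)c(Oc4ccc(-c5cc(=O)c6c(OCc7ccccc7)cc(OCc7ccccc7)cc6o5)cc4)c3o2)cc1
F4 | step 5 | ethyl 6-(4-{[5,7-bis(benzyloxy)-2-(4-methoxyphenyl)-4-oxo-4H-chromen-8-yl]oxy}phenyl)-2,4,6-trioxohexanoate | COc1ccc(-c2cc(=O)c3c(OCc4ccccc4)cc(OCc4ccccc4)c(Oc4ccc(C(=O)CC(=O)CC(=O)C(=O)OCC)cc4)c3o2)cc1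
F5 | step 5 | ethyl 6-(4-{[5,7-bis(benzyloxy)-2-(4-methoxyphenyl)-4-oxo-4H-chromen-8-yl]oxy}phenyl)-4-oxo-4H-pyran-2-carboxylate | COc1ccc(-c2cc(=O)c3c(OCc4ccccc4)cc(OCc4ccccc4)c(Oc4ccc(-c5cc(=O)cc(C(=O)OCC)o5)cc4)c3o2)cc1
F6 | step 5 | 6-(4-{[5,7-bis(benzyloxy)-2-(4-methoxyphenyl)-4-oxo-4H-chromen-8-yl]oxy}phenyl)-4-oxo-4H-pyran-2-carboxylic acid | COc1ccc(-c2cc(=O)c3c(OCc4ccccc4)cc(OCc4ccccc4)c(Oc4ccc(-c5cc(=O)cc(C(=O)O)o5)cc4)c3o2)cc1
F7 | step 5 | 6-(4-{[5,7-bis(benzyloxy)-2-(4-methoxyphenyl)-4-oxo-4H-chromen-8-yl]oxy}phenyl)-4-oxo-4H-pyran-2-carbonyl chloride | COc1ccc(-c2cc(=O)c3c(OCc4ccccc4)cc(OCc4ccccc4)c(Oc4ccc(-c5cc(=O)cc(C(=O)Cl)o5)cc4)c3o2)cc1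
F8 | step 7 | 2-[6-(4-{[5,7-bis(benzyloxy)-2-(4-methoxyphenyl)-4-oxo-4H-chromen-8-yl]oxy}phenyl)-4-oxo-4H-pyran-2-yl]-2-oxoacetaldehyde | COc1ccc(-c2cc(=O)c3c(OCc4ccccc4)cc(OCc4ccccc4)c(Oc4ccc(-c5cc(=O)cc(C(=O)C=O)o5)cc4)c3o2)cc1
F9 | step 7 | N'-[(E)-2-[6-(4-{[5,7-bis(benzyloxy)-2-(4-methoxyphenyl)-4-oxo-4H-chromen-8-yl]oxy}phenyl)-4-oxo-4H-pyran-2-yl]-2-oxoethylidene]-4-methylbenzenesulfonohydrazide | COc1ccc(-c2cc(=O)c3c(OCc4ccccc4)cc(OCc4ccccc4)c(Oc4ccc(-c5cc(=O)cc(C(=O)/C=N/NS(=O)(=O)c6ccc(C)cc6)o5)cc4)c3o2)cc1
F10 | step 2 | 5,7-bis(benzyloxy)-2-(4-methoxyphenyl)-4H-chromen-4-one | COc1ccc(-c2cc(=O)c3c(OCc4ccccc4)cc(OCc4ccccc4)cc3o2)cc1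
F11 | step 2 | 5,7-bis(benzyloxy)-8-iodo-2-(4-methoxyphenyl)-4H-chromen-4-one | COc1ccc(-c2cc(=O)c3c(OCc4ccccc4)cc(OCc4ccccc4)c(I)c3o2)cc1
F12 | step 2 | 5,7-bis(benzyloxy)-2-(4-methoxyphenyl)-8-(4,4,5,5-tetramethyl-1,3,2-dioxaborolan-2-yl)-4H-chromen-4-one | COc1ccc(-c2cc(=O)c3c(OCc4ccccc4)cc(OCc4ccccc4)c(B4OC(C)(C)C(C)(C)O4)c3o2)cc1
F13 | step 2 | 5,7-bis(benzyloxy)-8-hydroxy-2-(4-methoxyphenyl)-4H-chromen-4-one | COc1ccc(-c2cc(=O)c3c(OCc4ccccc4)cc(OCc4ccccc4)c(O)c3o2)cc1
F0 | step 10 | none | none
A1 | alternative 1 | methyl coumalate (methyl 2-oxo-2H-pyran-5-carboxylate) | COC(=O)c1ccc(=O)oc1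
A2 | alternative 1 | 1,5-bis(benzyloxy)-2-(ethynyloxy)-3-(methoxymethoxy)benzene | C#COc1c(OCOC)cc(OCc2ccccc2)cc1OCc1ccccc1
A3 | alternative 1 | methyl 4-[2,4-bis(benzyloxy)-6-(methoxymethoxy)phenoxy]benzoate | COC(=O)c1ccc(Oc2c(OCOC)cc(OCc3ccccc3)cc2OCc2ccccc2)cc1
A4 | alternative 2 | 3-(benzyloxy)-4-(4-bromophenoxy)cyclobut-2-en-1-one (racemic) | O=C1C=C(OCc2ccccc2)C1Oc1ccc(Br)cc1
A5 | alternative 2 | ethoxyacetylene | C#COCC
A6 | alternative 2 | 3-(benzyloxy)-2-(4-bromophenoxy)-5-ethoxyphenol | Oc1cc(OCC)cc(OCc2ccccc2)c1Oc1ccc(Br)cc1
A7 | alternative 3 | methyl 2-[1-(4-bromophenoxy)-2-oxopropyl]-6-(4-methoxyphenyl)-4-oxo-4H-pyran-3-carboxylate (racemic) | COC(=O)c1c(C(Oc2ccc(Br)cc2)C(C)=O)oc(-c2ccc(OC)cc2)cc1=O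
A8 | alternative 3 | 8-(4-bromophenoxy)-5,7-dihydroxy-2-(4-methoxyphenyl)-4H-chromen-4-one | COc1ccc(-c2cc(=O)c3c(O)cc(O)c(Oc4ccc(Br)cc4)c3o2)cc1
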